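Ring B is cut at C1–C8a (naphthalene numbering). There the quaternary CMe2 carbon C1 lies between the stereocentre C8a and the tetrasubstituted C2=C3 alkene, the pattern an ester-enolate Claisen shift leaves behind. Heating the silyl ketene acetal of δ-lactone 19, which carries a methyl and a tetrasubstituted alkenyl group on its carbinol carbon and a vinyl group on its β-carbon (future C4a), forms C1–C8a, moves the alkene to C2=C3, closes ring B and sets C8a cis to the C4a vinyl group in one operation (acid 22). Ring A follows by metathesis; a separately built, stereodefined 1,2-dioxane aldehyde is joined by Wittig reaction, diimide reduction and oxidation.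

Key step: step 9

Numbering: decalin atoms are C1–C8a as in naphthalene (C1 = CMe2, C2=C3, C4a/C8a ring fusion, C5=C6); in the 1,2-dioxane the CH carbon is C3 and the quaternary carbon is C6, as in the target.

Assumption: the (R,R) antipode of the bisphosphine in step 5 is taken to deliver the allyl group to the ketone face that gives the (R)-carbinol; if the sense proves opposite, the (S,S) antipode is used with no other change.

**Decalin half (steps 1–15)**

Step 1
Reactants: 1 3-methylbut-2-enal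
Product: 3 2-bromo-3-methylbut-2-enal, via 2,3-dibromo-3-methylbutanal 2 (not isolated)
Conditions: Br2, CH2Cl2, −20 °C; then Et3N, 0 °C to rt
Reagents that add atoms: bromine, BrBr
Why: Bromine addition to the enal followed by base-induced loss of HBr through the enolate (α-bromination of an enal by addition–elimination) can only return the conjugated tetrasubstituted α-bromo enal.

Step 2
Reactants: 3 2-bromo-3-methylbut-2-enal
Product: 4 2-bromo-3-methylbut-2-en-1-ol
Conditions: NaBH4, CeCl3·7H2O, MeOH, 0 °C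
Reagents that add atoms: none
Why: Luche reduction delivers hydride 1,2 to the enal and leaves the vinyl bromide untouched.

Step 3
Reactants: 4 2-bromo-3-methylbut-2-en-1-ol
Product: 5 [(2-bromo-3-methylbut-2-en-1-yl)oxy](tert-butyl)dimethylsilane
Conditions: TBSCl, imidazole, CH2Cl2, rt
Reagents that add atoms: tert-butyldimethylsilyl chloride, CC(C)(C)[Si](C)(C)Cl
Why: Routine silylation of a primary allylic alcohol gives an ether that survives organolithium, enolate, hydride and metathesis conditions and is removed by fluoride in step 14.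

Step 4
Reactants: 5 [(2-bromo-3-methylbut-2-en-1-yl)oxy](tert-butyl)dimethylsilane; 6 N-methoxy-N-methylacetamide
Product: 9 3-{[(tert-butyldimethylsilyl)oxy]methyl}-4-methylpent-3-en-2-one, via alkenyllithium 7 (not isolated), via lithium hemiaminal 8 (not isolated)
Conditions: t-BuLi (2.1 equiv), Et2O, −78 °C; then 6, −78 to 0 °C; aq. NH4Cl
Reagents that add atoms: none
Why: Bromine–lithium exchange at −78 °C (cold enough to prevent silyl migration from oxygen to carbon) followed by Weinreb amide acylation, whose chelated tetrahedral adduct prevents over-addition, gives the methyl ketone.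

Step 5
Reactants: 9 3-{[(tert-butyldimethylsilyl)oxy]methyl}-4-methylpent-3-en-2-one; 10 allylboronic acid pinacol ester
Product: 12 (4R)-5-{[(tert-butyldimethylsilyl)oxy]methyl}-4,6-dimethylhepta-1,5-dien-4-ol, via pinacol borate ester 11 (not isolated)
Conditions: CuF2·2H2O (3 mol %), (R,R)-iPr-DuPHOS (6 mol %), La(OiPr)3 (4.5 mol %), DMF, −40 °C; aq. NH4Cl
Reagents that add atoms: none
Why: Copper-catalysed enantioselective allylboration of a methyl ketone (chiral bisphosphine allylcopper adding through a six-membered transition state) distinguishes the methyl group from the bulky tetrasubstituted alkenyl group and sets the tertiary carbinol as R by catalyst control.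

Step 6
Reactants: 12 (4R)-5-{[(tert-butyldimethylsilyl)oxy]methyl}-4,6-dimethylhepta-1,5-dien-4-ol; 13 acryloyl chloride
Product: 15 (4R)-5-{[(tert-butyldimethylsilyl)oxy]methyl}-4,6-dimethylhepta-1,5-dien-4-yl acrylate, via potassium alkoxide 14 (not isolated)
Conditions: KN(SiMe3)2, THF, −78 °C; then 13, −78 to 0 °C
Reagents that add atoms: none
Why: O-acylation of the preformed potassium alkoxide overcomes the low reactivity of the hindered tertiary alcohol and does not touch the stereocentre.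

Step 7
Reactants: 15 (4R)-5-{[(tert-butyldimethylsilyl)oxy]methyl}-4,6-dimethylhepta-1,5-dien-4-yl acrylate
Product: 16 (6R)-6-{1-[(tert-butyldimethylsilyl)oxy]-3-methylbut-2-en-2-yl}-6-methyl-5,6-dihydro-2H-pyran-2-one
Conditions: second-generation Grubbs catalyst RuCl2(=CHPh)(PCy3)(H2IMes) (5 mol %), CH2Cl2 (5 mM), 40 °C
Reagents that add atoms: none
Why: Ring-closing metathesis between the allyl group and the acrylate closes the α,β-unsaturated δ-lactone with loss of ethene, the tetrasubstituted alkene being inert to the catalyst.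

Step 8
Reactants: 16 (6R)-6-{1-[(tert-butyldimethylsilyl)oxy]-3-methylbut-2-en-2-yl}-6-methyl-5,6-dihydro-2H-pyran-2-one; 17 vinylmagnesium bromide
Product: 19 (4S,6R)-6-{1-[(tert-butyldimethylsilyl)oxy]-3-methylbut-2-en-2-yl}-6-methyl-4-vinyltetrahydro-2H-pyran-2-one, via bromomagnesium enolate 18 (not isolated)
Conditions: CuI (1.1 equiv), 17 (2.2 equiv), THF/Me2S, −78 to −40 °C; aq. NH4Cl
Reagents that add atoms: none
Why: Conjugate addition of the divinylcuprate to the unsaturated lactone should occur on the ring face opposite the bulky alkenyl group on the carbinol carbon (syn to its small methyl group), so the vinyl-bearing stereocentre (S, future C4a) is set trans to the alkenyl group by substrate control.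

Step 9
Reactants: 19 (4S,6R)-6-{1-[(tert-butyldimethylsilyl)oxy]-3-methylbut-2-en-2-yl}-6-methyl-4-vinyltetrahydro-2H-pyran-2-one
Product: 22 (1S,6R)-3-{[(tert-butyldimethylsilyl)oxy]methyl}-2,2,4-trimethyl-6-vinylcyclohex-3-ene-1-carboxylic acid, via trimethylsilyl ketene acetal 20 (not isolated), via trimethylsilyl ester 21 (not isolated)
Conditions: Me3SiCl/Et3N, then LiN(iPr)2, THF, −78 °C to rt; toluene, 110 °C; then H2O/THF, citric acid, rt
Reagents that add atoms: none
Why: Deprotonation of the lactone at its only enolisable carbon (future C8a) in the presence of Me3SiCl gives the endocyclic silyl ketene acetal 20, which on heating undergoes an Ireland–Claisen [3,3] shift: the ketene acetal carbon bonds to the CMe2 terminus (C1) of the alkenyl group while the allylic C3–O bond breaks and the alkene moves to C2=C3. The closest known reaction type is the Claisen ring contraction of silyl ketene acetals of lactones that carry an alkenyl group on the carbinol carbon. Ring B (C8a, C4a, C4, C3, C2, C1) is closed in a pericyclic ring-contraction mode, through a boat-like transition state in which the lactone ring and the forming carbocycle share four atoms in a bicyclo[2.2.2]octane-like array with the alkenyl group axial. The new stereocentre C8a is controlled by the carbinol stereocentre (future C3): the bond can form only on the lactone face that carries the alkenyl group, and because the vinyl group on C4a lies on the other face, carboxyl and vinyl should emerge cis on ring B, after which the carbinol stereocentre is erased. The step needs rearrangement to outrun ionisation of the tertiary allylic C–O bond, which the internal silyl quench, the non-polar solvent and the intramolecular geometry are meant to secure. Formation of the carboxylate C=O drives the shift and pays for the congested bond between quaternary C1 and tertiary C8a.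

Step 10
Reactants: 22 (1S,6R)-3-{[(tert-butyldimethylsilyl)oxy]methyl}-2,2,4-trimethyl-6-vinylcyclohex-3-ene-1-carboxylic acid
Product: 23 [(1S,6R)-3-{[(tert-butyldimethylsilyl)oxy]methyl}-2,2,4-trimethyl-6-vinylcyclohex-3-en-1-yl]methanol
Conditions: LiAlH4, THF, 0 to 40 °C; aq. NaOH work-up
Reagents that add atoms: none
Why: Hydride reduction of the carboxylic acid gives the primary alcohol (future C8) and spares the silyl ether and both alkenes.

Step 11
Reactants: 23 [(1S,6R)-3-{[(tert-butyldimethylsilyl)oxy]methyl}-2,2,4-trimethyl-6-vinylcyclohex-3-en-1-yl]methanol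
Product: 24 tert-butyl{[(5S,6R)-configured ring B iodide]}: the 1-(iodomethyl) analogue of 23, C8a–CH2I cis to the C4a vinyl group
Conditions: I2, PPh3, imidazole, CH2Cl2, 0 °C to rt
Reagents that add atoms: iodine, II
Why: Appel-type iodination converts the primary, β-branched alcohol into the iodide under neutral conditions without disturbing the adjacent stereocentres.

Step 12
Reactants: 24 ring B iodide (C8a–CH2I, C4a–vinyl, cis); 25 (2-methylallyl)magnesium chloride
Product: 26 ring B diene: the 1-(3-methylbut-3-en-1-yl) analogue of 23, cis to the C4a vinyl group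
Conditions: CuI (10 mol %), 25 (2 equiv), THF, −20 °C to rt
Reagents that add atoms: none
Why: Copper-catalysed coupling of the allylic Grignard reagent with the primary iodide (sp3–sp3 coupling through a methallyl cuprate) appends C7, C6 and the C6 methyl group, a displacement that is known for comparably hindered cyclogeranyl-type halides.

Step 13
Reactants: 26 ring B diene (C8a–CH2CH2C(CH3)=CH2, C4a–vinyl, cis)
Product: 27 tert-butyldimethyl{[(4aR,8aS)-1,1,3,6-tetramethyl-1,4,4a,7,8,8a-hexahydronaphthalen-2-yl]methoxy}silane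
Conditions: second-generation Grubbs catalyst RuCl2(=CHPh)(PCy3)(H2IMes) (5 mol %), CH2Cl2, 40 °C
Reagents that add atoms: none
Why: Ring-closing metathesis between the C4a vinyl group and the 1,1-disubstituted alkene closes ring A as the trisubstituted C5=C6 cyclohexene; the cis arms fix the cis ring fusion and the tetrasubstituted C2=C3 alkene does not take part.

Step 14
Reactants: 27 tert-butyldimethyl{[(4aR,8aS)-1,1,3,6-tetramethyl-1,4,4a,7,8,8a-hexahydronaphthalen-2-yl]methoxy}silane
Product: 28 [(4aR,8aS)-1,1,3,6-tetramethyl-1,4,4a,7,8,8a-hexahydronaphthalen-2-yl]methanol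
Conditions: Bu4NF, THF, 0 °C to rt
Reagents that add atoms: none
Why: Fluoride cleaves the silyl ether and frees the allylic alcohol.

Step 15
Reactants: 28 [(4aR,8aS)-1,1,3,6-tetramethyl-1,4,4a,7,8,8a-hexahydronaphthalen-2-yl]methanol
Product: 29 {[(4aR,8aS)-1,1,3,6-tetramethyl-1,4,4a,7,8,8a-hexahydronaphthalen-2-yl]methyl}triphenylphosphonium bromide
Conditions: PPh3·HBr, MeOH, rt
Reagents that add atoms: triphenylphosphine hydrobromide, [PH+](c1ccccc1)(c1ccccc1)c1ccccc1.[Br-]
Why: Direct conversion of an allylic alcohol into its phosphonium salt (the protonated alcohol ionises and triphenylphosphine captures the primary terminus) is the standard preparation of the closely related β-cyclogeranyl salt.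

**Dioxane half (steps 16–26)**

Step 16
Reactants: 30 geraniol
Product: 31 [(2R,3R)-3-methyl-3-(4-methylpent-3-en-1-yl)oxiran-2-yl]methanol
Conditions: Ti(OiPr)4 (5 mol %), D-(−)-diethyl tartrate (7 mol %), t-BuOOH, 4 Å molecular sieves, CH2Cl2, −20 °C
Reagents that add atoms: tert-butyl hydroperoxide, CC(C)(C)OO
Why: Sharpless asymmetric epoxidation with the D-tartrate ligand delivers oxygen to the face of the (E)-allylic alcohol that gives the (2R,3R)-epoxide, fixing the quaternary carbon that becomes C6 of the dioxane.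

Step 17
Reactants: 31 [(2R,3R)-3-methyl-3-(4-methylpent-3-en-1-yl)oxiran-2-yl]methanol
Product: 32 tert-butyl{[(2R,3R)-3-methyl-3-(4-methylpent-3-en-1-yl)oxiran-2-yl]methoxy}diphenylsilane
Conditions: TBDPSCl, imidazole, CH2Cl2, 0 °C to rt
Reagents that add atoms: tert-butyldiphenylsilyl chloride, CC(C)(C)[Si](Cl)(c1ccccc1)c1ccccc1
Why: Silylation of the primary alcohol gives an acid-stable ether that will not take part in the later epoxide opening as an acyl group could.

Step 18
Reactants: 32 tert-butyl{[(2R,3R)-3-methyl-3-(4-methylpent-3-en-1-yl)oxiran-2-yl]methoxy}diphenylsilane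
Product: 34 3-[(2R,3R)-3-{[(tert-butyldiphenylsilyl)oxy]methyl}-2-methyloxiran-2-yl]propanal, via secondary ozonide 33 (not isolated)
Conditions: O3, CH2Cl2, −78 °C; then PPh3, −78 °C to rt
Reagents that add atoms: ozone, [O-][O+]=O
Why: Ozonolysis of the only alkene with reductive work-up releases the aldehyde and acetone, the epoxide and silyl ether being inert to ozone.

Step 19
Reactants: 34 3-[(2R,3R)-3-{[(tert-butyldiphenylsilyl)oxy]methyl}-2-methyloxiran-2-yl]propanal; 35 (4R)-4-benzyl-3-propanoyl-1,3-oxazolidin-2-one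
Product: 38 (4R)-4-benzyl-3-[(2R,3S)-5-[(2R,3R)-3-{[(tert-butyldiphenylsilyl)oxy]methyl}-2-methyloxiran-2-yl]-3-hydroxy-2-methylpentanoyl]-1,3-oxazolidin-2-one, via dibutylboron enolate 36 (not isolated), via dibutylboron aldolate 37 (not isolated)
Conditions: 35, Bu2BOTf (1.05 equiv), iPr2NEt (1.2 equiv), CH2Cl2, −78 to 0 °C; then 34, −78 to 0 °C; pH 7 buffer, MeOH, H2O2, 0 °C
Reagents that add atoms: none
Why: Evans syn-aldol reaction: the (Z)-boron enolate of the (R)-benzyl oxazolidinone adds through a Zimmerman–Traxler chair to give the (2R,3S) syn adduct by auxiliary control, and the enolate is preformed with only a slight excess of Bu2BOTf so that no free Lewis acid meets the epoxide.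

Step 20
Reactants: 38 (4R)-4-benzyl-3-[(2R,3S)-5-[(2R,3R)-3-{[(tert-butyldiphenylsilyl)oxy]methyl}-2-methyloxiran-2-yl]-3-hydroxy-2-methylpentanoyl]-1,3-oxazolidin-2-one
Product: 39 (2S,3S)-5-[(2R,3R)-3-{[(tert-butyldiphenylsilyl)oxy]methyl}-2-methyloxiran-2-yl]-2-methylpentane-1,3-diol
Conditions: LiBH4, MeOH (1 equiv), THF, 0 °C
Reagents that add atoms: none
Why: Reductive cleavage of the N-acyl oxazolidinone with borohydride gives the 1,3-diol and returns the auxiliary, the trisubstituted epoxide not being opened at 0 °C.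

Step 21
Reactants: 39 (2S,3S)-5-[(2R,3R)-3-{[(tert-butyldiphenylsilyl)oxy]methyl}-2-methyloxiran-2-yl]-2-methylpentane-1,3-diol
Product: 40 (2S,3S)-1-[(tert-butyldiphenylsilyl)oxy]-5-[(2R,3R)-3-{[(tert-butyldiphenylsilyl)oxy]methyl}-2-methyloxiran-2-yl]-2-methylpentan-3-ol
Conditions: TBDPSCl (1.05 equiv), imidazole, CH2Cl2, 0 °C
Reagents that add atoms: tert-butyldiphenylsilyl chloride, CC(C)(C)[Si](Cl)(c1ccccc1)c1ccccc1
Why: The bulky silyl chloride selects the primary over the secondary hydroxyl group (selective silylation).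

Step 22
Reactants: 40 (2S,3S)-1-[(tert-butyldiphenylsilyl)oxy]-5-[(2R,3R)-3-{[(tert-butyldiphenylsilyl)oxy]methyl}-2-methyloxiran-2-yl]-2-methylpentan-3-ol
Product: 41 (2S,3S)-1-[(tert-butyldiphenylsilyl)oxy]-5-[(2R,3R)-3-{[(tert-butyldiphenylsilyl)oxy]methyl}-2-methyloxiran-2-yl]-2-methylpentan-3-yl methanesulfonate
Conditions: MsCl, Et3N, CH2Cl2, 0 °C
Reagents that add atoms: methanesulfonyl chloride, CS(=O)(=O)Cl
Why: Sulfonylation turns the secondary alcohol into the leaving group for the later ring closure without change of configuration.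

Step 23
Reactants: 41 (2S,3S)-1-[(tert-butyldiphenylsilyl)oxy]-5-[(2R,3R)-3-{[(tert-butyldiphenylsilyl)oxy]methyl}-2-methyloxiran-2-yl]-2-methylpentan-3-yl methanesulfonate
Product: 42 (2S,3S,6S,7R)-1,8-bis[(tert-butyldiphenylsilyl)oxy]-6-hydroperoxy-7-hydroxy-2,6-dimethyloctan-3-yl methanesulfonate
Conditions: H2O2 (anhydrous, in Et2O, 10 equiv), H3PMo12O40 (5 mol %), Et2O, 0 °C to rt
Reagents that add atoms: hydrogen peroxide, OO
Why: Acid-catalysed perhydrolysis of the epoxide (ring opening by H2O2 under phosphomolybdic acid catalysis) should occur at the tertiary carbon, the better cation-stabilising site and the one remote from the electron-withdrawing CH2O group, with inversion, giving the (S)-tertiary hydroperoxide.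

Step 24
Reactants: 42 (2S,3S,6S,7R)-1,8-bis[(tert-butyldiphenylsilyl)oxy]-6-hydroperoxy-7-hydroxy-2,6-dimethyloctan-3-yl methanesulfonate
Product: 43 (1R)-2-[(tert-butyldiphenylsilyl)oxy]-1-[(3S,6R)-6-{(2S)-1-[(tert-butyldiphenylsilyl)oxy]propan-2-yl}-3-methyl-1,2-dioxan-3-yl]ethan-1-ol
Conditions: CsOH·H2O (1.1 equiv), DMF, 0 °C to rt
Reagents that add atoms: none
Why: Intramolecular alkylation of the hydroperoxide anion (far more acidic and nucleophilic than the neighbouring alcohol) by the secondary mesylate, a 6-exo-tet SN2 displacement with inversion, closes the 1,2-dioxane and sets its CH carbon as R.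

Step 25
Reactants: 43 (1R)-2-[(tert-butyldiphenylsilyl)oxy]-1-[(3S,6R)-6-{(2S)-1-[(tert-butyldiphenylsilyl)oxy]propan-2-yl}-3-methyl-1,2-dioxan-3-yl]ethan-1-ol
Product: 44 (1R)-1-[(3S,6R)-6-[(2S)-1-hydroxypropan-2-yl]-3-methyl-1,2-dioxan-3-yl]ethane-1,2-diol
Conditions: HF·pyridine, pyridine, THF, 0 °C to rt
Reagents that add atoms: none
Why: Fluoride cleaves both silyl ethers under buffered conditions that leave the dialkyl peroxide untouched.

Step 26
Reactants: 44 (1R)-1-[(3S,6R)-6-[(2S)-1-hydroxypropan-2-yl]-3-methyl-1,2-dioxan-3-yl]ethane-1,2-diol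
Product: 45 (3S,6R)-6-[(2S)-1-hydroxypropan-2-yl]-3-methyl-1,2-dioxane-3-carbaldehyde
Conditions: NaIO4, THF/H2O (pH 7 buffer), 0 °C
Reagents that add atoms: none
Why: Periodate glycol cleavage removes the terminal carbon as formaldehyde and unveils the α-peroxy aldehyde, which has no α-hydrogen and cannot epimerise, while the isolated primary alcohol is not a 1,2-diol and is untouched.

**Union and end game (steps 27–29)**

Step 27
Reactants: 29 {[(4aR,8aS)-1,1,3,6-tetramethyl-1,4,4a,7,8,8a-hexahydronaphthalen-2-yl]methyl}triphenylphosphonium bromide; 45 (3S,6R)-6-[(2S)-1-hydroxypropan-2-yl]-3-methyl-1,2-dioxane-3-carbaldehyde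
Product: 47 (2S)-2-[(3R,6S)-6-methyl-6-{2-[(4aR,8aS)-1,1,3,6-tetramethyl-1,4,4a,7,8,8a-hexahydronaphthalen-2-yl]ethenyl}-1,2-dioxan-3-yl]propan-1-ol (E/Z mixture), via phosphonium ylide 46 (not isolated)
Conditions: 29 (1.3 equiv), KN(SiMe3)2 (1.25 equiv), THF, −78 to 0 °C; then 45, −78 °C to rt
Reagents that add atoms: none
Why: Wittig olefination of the non-enolisable α-peroxy aldehyde with the semi-stabilised allylic ylide joins the two halves as a diene of either geometry (the new alkene is reduced next), and the ylide is not basic enough to deprotonate the free alcohol.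

Step 28
Reactants: 47 (2S)-2-[(3R,6S)-6-methyl-6-{2-[(4aR,8aS)-1,1,3,6-tetramethyl-1,4,4a,7,8,8a-hexahydronaphthalen-2-yl]ethenyl}-1,2-dioxan-3-yl]propan-1-ol
Product: 48 (2S)-2-[(3R,6R)-6-methyl-6-{2-[(4aR,8aS)-1,1,3,6-tetramethyl-1,4,4a,7,8,8a-hexahydronaphthalen-2-yl]ethyl}-1,2-dioxan-3-yl]propan-1-ol
Conditions: KO2CN=NCO2K, AcOH, pyridine/MeOH, 0 °C to rt, added in portions
Reagents that add atoms: none
Why: Diimide reduction transfers hydrogen to the least substituted alkene, so the 1,2-disubstituted linker alkene should be saturated while the trisubstituted C5=C6 alkene, the tetrasubstituted C2=C3 alkene and the O–O bond, which would not survive catalytic hydrogenation, remain.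

Step 29
Reactants: 48 (2S)-2-[(3R,6R)-6-methyl-6-{2-[(4aR,8aS)-1,1,3,6-tetramethyl-1,4,4a,7,8,8a-hexahydronaphthalen-2-yl]ethyl}-1,2-dioxan-3-yl]propan-1-ol
Product: 50 (2R)-2-[(3R,6R)-6-methyl-6-{2-[(4aR,8aS)-1,1,3,6-tetramethyl-1,4,4a,7,8,8a-hexahydronaphthalen-2-yl]ethyl}-1,2-dioxan-3-yl]propanoic acid (target), via aldehyde 49 (not isolated)
Conditions: TEMPO (20 mol %), PhI(OAc)2 (2.5 equiv), MeCN/H2O (pH 7 phosphate buffer), rt
Reagents that add atoms: water, O
Why: Oxoammonium-mediated oxidation (TEMPO with PhI(OAc)2 in aqueous acetonitrile) takes the primary alcohol through the aldehyde hydrate to the carboxylic acid under near-neutral conditions that should spare the peroxide, both alkenes and the α-stereocentre.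

**Compound list**

1 | 3-methylbut-2-enal | CC(C)=CC=O | starting material
2 | 2,3-dibromo-3-methylbutanal | CC(C)(Br)C(Br)C=O | intermediate
3 | 2-bromo-3-methylbut-2-enal | CC(C)=C(Br)C=O | intermediate
4 | 2-bromo-3-methylbut-2-en-1-ol | CC(C)=C(Br)CO | intermediate
5 | [(2-bromo-3-methylbut-2-en-1-yl)oxy](tert-butyl)dimethylsilane | CC(C)=C(Br)CO[Si](C)(C)C(C)(C)C | intermediate
6 | N-methoxy-N-methylacetamide | CC(=O)N(C)OC | starting material
7 | {1-[(tert-butyldimethylsilyl)oxy]-3-methylbut-2-en-2-yl}lithium | CC(C)=C([Li])CO[Si](C)(C)C(C)(C)C | intermediate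
8 | lithium 3-{[(tert-butyldimethylsilyl)oxy]methyl}-2-[methoxy(methyl)amino]-4-methylpent-3-en-2-olate | CC(O[Li])(N(C)OC)C(CO[Si](C)(C)C(C)(C)C)=C(C)C | intermediate
9 | 3-{[(tert-butyldimethylsilyl)oxy]methyl}-4-methylpent-3-en-2-one | CC(=O)C(CO[Si](C)(C)C(C)(C)C)=C(C)C | intermediate
10 | allylboronic acid pinacol ester | C=CCB1OC(C)(C)C(C)(C)O1 | starting material
11 | pinacol borate ester of 12 | C=CC[C@@](C)(OB1OC(C)(C)C(C)(C)O1)C(CO[Si](C)(C)C(C)(C)C)=C(C)C | intermediate
12 | (4R)-5-{[(tert-butyldimethylsilyl)oxy]methyl}-4,6-dimethylhepta-1,5-dien-4-ol | C=CC[C@@](C)(O)C(CO[Si](C)(C)C(C)(C)C)=C(C)C | intermediate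
13 | acryloyl chloride | C=CC(Cl)=O | starting material
14 | potassium alkoxide of 12 | C=CC[C@@](C)(O[K])C(CO[Si](C)(C)C(C)(C)C)=C(C)C | intermediate
15 | (4R)-5-{[(tert-butyldimethylsilyl)oxy]methyl}-4,6-dimethylhepta-1,5-dien-4-yl acrylate | C=CC[C@@](C)(OC(=O)C=C)C(CO[Si](C)(C)C(C)(C)C)=C(C)C | intermediate
16 | (6R)-6-{1-[(tert-butyldimethylsilyl)oxy]-3-methylbut-2-en-2-yl}-6-methyl-5,6-dihydro-2H-pyran-2-one | O=C1C=CC[C@@](C)(O1)C(CO[Si](C)(C)C(C)(C)C)=C(C)C | intermediate
17 | vinylmagnesium bromide | C=C[Mg]Br | starting material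
18 | bromomagnesium enolate of 19 | Br[Mg]OC1=C[C@@H](C=C)C[C@@](C)(O1)C(CO[Si](C)(C)C(C)(C)C)=C(C)C | intermediate
19 | (4S,6R)-6-{1-[(tert-butyldimethylsilyl)oxy]-3-methylbut-2-en-2-yl}-6-methyl-4-vinyltetrahydro-2H-pyran-2-one (precursor of the key step) | O=C1C[C@@H](C=C)C[C@@](C)(O1)C(CO[Si](C)(C)C(C)(C)C)=C(C)C | intermediate
20 | trimethylsilyl ketene acetal of 19 | C[Si](C)(C)OC1=C[C@@H](C=C)C[C@@](C)(O1)C(CO[Si](C)(C)C(C)(C)C)=C(C)C | intermediate
21 | trimethylsilyl ester of 22 | C[Si](C)(C)OC(=O)[C@H]1[C@@H](C=C)CC(C)=C(CO[Si](C)(C)C(C)(C)C)C1(C)C | intermediate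
22 | (1S,6R)-3-{[(tert-butyldimethylsilyl)oxy]methyl}-2,2,4-trimethyl-6-vinylcyclohex-3-ene-1-carboxylic acid (product of the key step; carboxyl and vinyl cis) | OC(=O)[C@H]1[C@@H](C=C)CC(C)=C(CO[Si](C)(C)C(C)(C)C)C1(C)C | intermediate
23 | [(1S,6R)-3-{[(tert-butyldimethylsilyl)oxy]methyl}-2,2,4-trimethyl-6-vinylcyclohex-3-en-1-yl]methanol | OC[C@H]1[C@@H](C=C)CC(C)=C(CO[Si](C)(C)C(C)(C)C)C1(C)C | intermediate
24 | ring B iodide: 1-(iodomethyl) analogue of 23, CH2I cis to vinyl | IC[C@H]1[C@@H](C=C)CC(C)=C(CO[Si](C)(C)C(C)(C)C)C1(C)C | intermediate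
25 | (2-methylallyl)magnesium chloride | CC(=C)C[Mg]Cl | starting material
26 | ring B diene: 1-(3-methylbut-3-en-1-yl) analogue of 23, cis to vinyl | C=C(C)CC[C@H]1[C@@H](C=C)CC(C)=C(CO[Si](C)(C)C(C)(C)C)C1(C)C | intermediate
27 | tert-butyldimethyl{[(4aR,8aS)-1,1,3,6-tetramethyl-1,4,4a,7,8,8a-hexahydronaphthalen-2-yl]methoxy}silane | CC1=C[C@H]2CC(C)=C(CO[Si](C)(C)C(C)(C)C)C(C)(C)[C@H]2CC1 | intermediate
28 | [(4aR,8aS)-1,1,3,6-tetramethyl-1,4,4a,7,8,8a-hexahydronaphthalen-2-yl]methanol | CC1=C[C@H]2CC(C)=C(CO)C(C)(C)[C@H]2CC1 | intermediate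
29 | {[(4aR,8aS)-1,1,3,6-tetramethyl-1,4,4a,7,8,8a-hexahydronaphthalen-2-yl]methyl}triphenylphosphonium bromide | CC1=C[C@H]2CC(C)=C(C[P+](c3ccccc3)(c3ccccc3)c3ccccc3)C(C)(C)[C@H]2CC1.[Br-] | intermediate
30 | geraniol | CC(C)=CCC/C(C)=C/CO | starting material
31 | [(2R,3R)-3-methyl-3-(4-methylpent-3-en-1-yl)oxiran-2-yl]methanol | CC(C)=CCC[C@@]1(C)O[C@@H]1CO | intermediate
32 | tert-butyl{[(2R,3R)-3-methyl-3-(4-methylpent-3-en-1-yl)oxiran-2-yl]methoxy}diphenylsilane | CC(C)=CCC[C@@]1(C)O[C@@H]1CO[Si](c2ccccc2)(c2ccccc2)C(C)(C)C | intermediate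
33 | secondary ozonide of 32 (3,3-dimethyl-1,2,4-trioxolane) | CC1(C)OC(CC[C@@]2(C)O[C@@H]2CO[Si](c3ccccc3)(c3ccccc3)C(C)(C)C)OO1 | intermediate
34 | 3-[(2R,3R)-3-{[(tert-butyldiphenylsilyl)oxy]methyl}-2-methyloxiran-2-yl]propanal | O=CCC[C@@]1(C)O[C@@H]1CO[Si](c2ccccc2)(c2ccccc2)C(C)(C)C | intermediate
35 | (4R)-4-benzyl-3-propanoyl-1,3-oxazolidin-2-one | CCC(=O)N1[C@H](Cc2ccccc2)COC1=O | starting material
36 | (Z)-dibutylboron enolate of 35 | C/C=C(\OB(CCCC)CCCC)N1[C@H](Cc2ccccc2)COC1=O | intermediate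
37 | dibutylboron aldolate of 38 | O=C(N1[C@H](Cc2ccccc2)COC1=O)[C@H](C)[C@@H](OB(CCCC)CCCC)CC[C@@]3(C)O[C@@H]3CO[Si](c4ccccc4)(c4ccccc4)C(C)(C)C | intermediate
38 | (4R)-4-benzyl-3-[(2R,3S)-5-[(2R,3R)-3-{[(tert-butyldiphenylsilyl)oxy]methyl}-2-methyloxiran-2-yl]-3-hydroxy-2-methylpentanoyl]-1,3-oxazolidin-2-one | O=C(N1[C@H](Cc2ccccc2)COC1=O)[C@H](C)[C@@H](O)CC[C@@]3(C)O[C@@H]3CO[Si](c4ccccc4)(c4ccccc4)C(C)(C)C | intermediate
39 | (2S,3S)-5-[(2R,3R)-3-{[(tert-butyldiphenylsilyl)oxy]methyl}-2-methyloxiran-2-yl]-2-methylpentane-1,3-diol | OC[C@H](C)[C@@H](O)CC[C@@]1(C)O[C@@H]1CO[Si](c2ccccc2)(c2ccccc2)C(C)(C)C | intermediate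
40 | (2S,3S)-1-[(tert-butyldiphenylsilyl)oxy]-5-[(2R,3R)-3-{[(tert-butyldiphenylsilyl)oxy]methyl}-2-methyloxiran-2-yl]-2-methylpentan-3-ol | CC(C)(C)[Si](c1ccccc1)(c1ccccc1)OC[C@H](C)[C@@H](O)CC[C@@]2(C)O[C@@H]2CO[Si](c3ccccc3)(c3ccccc3)C(C)(C)C | intermediate
41 | (2S,3S)-1-[(tert-butyldiphenylsilyl)oxy]-5-[(2R,3R)-3-{[(tert-butyldiphenylsilyl)oxy]methyl}-2-methyloxiran-2-yl]-2-methylpentan-3-yl methanesulfonate | CC(C)(C)[Si](c1ccccc1)(c1ccccc1)OC[C@H](C)[C@@H](OS(C)(=O)=O)CC[C@@]2(C)O[C@@H]2CO[Si](c3ccccc3)(c3ccccc3)C(C)(C)C | intermediate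
42 | (2S,3S,6S,7R)-1,8-bis[(tert-butyldiphenylsilyl)oxy]-6-hydroperoxy-7-hydroxy-2,6-dimethyloctan-3-yl methanesulfonate | CC(C)(C)[Si](c1ccccc1)(c1ccccc1)OC[C@H](C)[C@@H](OS(C)(=O)=O)CC[C@](C)(OO)[C@H](O)CO[Si](c2ccccc2)(c2ccccc2)C(C)(C)C | intermediate
43 | (1R)-2-[(tert-butyldiphenylsilyl)oxy]-1-[(3S,6R)-6-{(2S)-1-[(tert-butyldiphenylsilyl)oxy]propan-2-yl}-3-methyl-1,2-dioxan-3-yl]ethan-1-ol | CC(C)(C)[Si](c1ccccc1)(c1ccccc1)OC[C@H](C)[C@H]2CC[C@](C)(OO2)[C@H](O)CO[Si](c3ccccc3)(c3ccccc3)C(C)(C)C | intermediate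
44 | (1R)-1-[(3S,6R)-6-[(2S)-1-hydroxypropan-2-yl]-3-methyl-1,2-dioxan-3-yl]ethane-1,2-diol | OC[C@H](C)[C@H]1CC[C@](C)(OO1)[C@H](O)CO | intermediate
45 | (3S,6R)-6-[(2S)-1-hydroxypropan-2-yl]-3-methyl-1,2-dioxane-3-carbaldehyde | OC[C@H](C)[C@H]1CC[C@](C)(OO1)C=O | intermediate
46 | ylide from 29: {[(4aR,8aS)-1,1,3,6-tetramethyl-1,4,4a,7,8,8a-hexahydronaphthalen-2-yl]methylidene}triphenylphosphorane | CC1=C[C@H]2CC(C)=C(C=P(c3ccccc3)(c3ccccc3)c3ccccc3)C(C)(C)[C@H]2CC1 | intermediate
47 | (2S)-2-[(3R,6S)-6-methyl-6-{2-[(4aR,8aS)-1,1,3,6-tetramethyl-1,4,4a,7,8,8a-hexahydronaphthalen-2-yl]ethenyl}-1,2-dioxan-3-yl]propan-1-ol (E/Z mixture) | CC1=C[C@H]2CC(C)=C(C=C[C@]3(C)CC[C@H]([C@@H](C)CO)OO3)C(C)(C)[C@H]2CC1 | intermediate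
48 | (2S)-2-[(3R,6R)-6-methyl-6-{2-[(4aR,8aS)-1,1,3,6-tetramethyl-1,4,4a,7,8,8a-hexahydronaphthalen-2-yl]ethyl}-1,2-dioxan-3-yl]propan-1-ol | CC1=C[C@H]2CC(C)=C(CC[C@]3(C)CC[C@H]([C@@H](C)CO)OO3)C(C)(C)[C@H]2CC1 | intermediate
49 | (2R)-2-[(3R,6R)-6-methyl-6-{2-[(4aR,8aS)-1,1,3,6-tetramethyl-1,4,4a,7,8,8a-hexahydronaphthalen-2-yl]ethyl}-1,2-dioxan-3-yl]propanal | CC1=C[C@H]2CC(C)=C(CC[C@]3(C)CC[C@H]([C@@H](C)C=O)OO3)C(C)(C)[C@H]2CC1 | intermediate
50 | (2R)-2-[(3R,6R)-6-methyl-6-{2-[(4aR,8aS)-1,1,3,6-tetramethyl-1,4,4a,7,8,8a-hexahydronaphthalen-2-yl]ethyl}-1,2-dioxan-3-yl]propanoic acid | CC1=C[C@H]2CC(C)=C(CC[C@]3(C)CC[C@H]([C@@H](C)C(=O)O)OO3)C(C)(C)[C@H]2CC1 | target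

**Step count and risk**

Total step count: 29 (15 for the decalin phosphonium salt, 11 for the dioxane aldehyde, 3 after the union).
Longest linear sequence: 18 steps (steps 1–15, then 27–29).

Steps most likely to fail:

1. Step 9 (key step). The boat-like transition state places a CMe2 terminus over a substituted ketene acetal carbon; at the temperature needed, the silyl ketene acetal may instead ionise at the tertiary allylic C–O bond and eliminate, or desilylate back to the lactone. Fallback: ring B is assembled anionically, setting out from acryloyl chloride 13 and vinylmagnesium bromide 17 and returning at acid 22. Commercial (S)-pent-4-en-2-ol F1 is acylated with 13 (Et3N, 4-dimethylaminopyridine) to (S)-pent-4-en-2-yl acrylate F2. Ring-closing metathesis with the second-generation Grubbs catalyst gives (6S)-6-methyl-5,6-dihydro-2H-pyran-2-one F3, and the divinylcuprate from 17 and CuI adds trans to the methyl group to give (4S,6S)-6-methyl-4-vinyltetrahydro-2H-pyran-2-one F4. Its lithium enolate (LiN(iPr)2, THF, −78 °C) undergoes Michael addition, anti to the vinyl group, to ethyl 2-(diethoxyphosphoryl)-3-methylbut-2-enoate F5 (from triethyl phosphonoacetate and acetone, TiCl4, pyridine). This forms the C1–C8a bond with the same relative configuration as the rearrangement and gives the Michael adduct F6. Saponification of the lactone (KOH, THF/H2O) gives the potassium hydroxy carboxylate F7, and oxidation of its secondary alcohol (TEMPO, NaOCl, NaHCO3) gives the keto acid F8. An intramolecular Horner–Wadsworth–Emmons reaction (NaH, THF) then closes ring B at C2=C3 to give the ring B acid ester F9. Reduction of the ethyl ester in the presence of the carboxylate (i-Bu2AlH, toluene, −78 °C) gives the hydroxy acid F10. Silylation of both hydroxyl and carboxyl groups (TBSCl, imidazole) gives the bis-silyl compound F11, and cleavage of the silyl ester (K2CO3, MeOH) gives 22.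

2. Step 27. Addition of the hindered ylide to the neopentyl-type aldehyde may be slow enough that the ylide instead attacks or fragments the O–O bond. Fallback: the union is moved to sulfone-carbanion chemistry, setting out from alcohol 28 and returning at diene 47. A Mitsunobu reaction of 28 with 1-phenyl-1H-tetrazole-5-thiol (PPh3, diisopropyl azodicarboxylate) gives the tetrazolyl sulfide F12. Chemoselective sulfur oxidation (H2O2, (NH4)6Mo7O24, EtOH, 0 °C) gives the tetrazolyl sulfone F13. Its potassium anion (KN(SiMe3)2, 1,2-dimethoxyethane, −60 °C) adds to aldehyde 45 and collapses with loss of sulfur dioxide and the tetrazolone salt (Julia–Kocienski olefination) to give 47.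

3. Step 23. Opening of the epoxide may pass through a free tertiary cation, which would erode the inversion at the future C6, or divert to hydride-shift (carbonyl-forming) rearrangement. Fallback: the order of the two C–O bond formations is reversed, setting out from mesylate 41 and returning at dioxane 43. Displacement of the mesylate with 2-methoxyprop-2-yl hydroperoxide (CsOH·H2O, DMF, 0 °C to rt) with inversion gives the peroxyketal F14. Mild acid (AcOH/H2O/THF) frees the secondary hydroperoxy epoxide F15. The tethered hydroperoxide then opens the epoxide at its tertiary carbon in a 6-exo ring closure with inversion (camphorsulfonic acid, CH2Cl2, 0 °C), delivered intramolecularly so that it outruns cation formation, to give 43.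

Further compounds
F1 | step 9 | (S)-pent-4-en-2-ol | C=CC[C@H](C)O
F2 | step 9 | (S)-pent-4-en-2-yl acrylate | C=CC[C@H](C)OC(=O)C=C
F3 | step 9 | (6S)-6-methyl-5,6-dihydro-2H-pyran-2-one | C[C@H]1CC=CC(=O)O1
F4 | step 9 | (4S,6S)-6-methyl-4-vinyltetrahydro-2H-pyran-2-one | O=C1C[C@@H](C=C)C[C@H](C)O1
F5 | step 9 | ethyl 2-(diethoxyphosphoryl)-3-methylbut-2-enoate | CCOC(=O)C(=C(C)C)P(=O)(OCC)OCC
F6 | step 9 | Michael adduct: lactone F4 bearing a 1-(diethoxyphosphoryl)-1-(ethoxycarbonyl)-2-methylpropan-2-yl group at the α-carbon, trans to vinyl | O=C1[C@H](C(C)(C)C(C(=O)OCC)P(=O)(OCC)OCC)[C@@H](C=C)C[C@H](C)O1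
F7 | step 9 | potassium hydroxy carboxylate from F6 | [K+].[O-]C(=O)[C@H](C(C)(C)C(C(=O)OCC)P(=O)(OCC)OCC)[C@@H](C=C)C[C@H](C)O
F8 | step 9 | keto acid from F7 | OC(=O)[C@H](C(C)(C)C(C(=O)OCC)P(=O)(OCC)OCC)[C@@H](C=C)CC(C)=O
F9 | step 9 | (1S,6R)-3-(ethoxycarbonyl)-2,2,4-trimethyl-6-vinylcyclohex-3-ene-1-carboxylic acid | OC(=O)[C@H]1[C@@H](C=C)CC(C)=C(C(=O)OCC)C1(C)C
F10 | step 9 | (1S,6R)-3-(hydroxymethyl)-2,2,4-trimethyl-6-vinylcyclohex-3-ene-1-carboxylic acid | OC(=O)[C@H]1[C@@H](C=C)CC(C)=C(CO)C1(C)C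
F11 | step 9 | tert-butyldimethylsilyl ester of 22 | CC(C)(C)[Si](C)(C)OC(=O)[C@H]1[C@@H](C=C)CC(C)=C(CO[Si](C)(C)C(C)(C)C)C1(C)C
F12 | step 27 | 1-phenyl-5-({[(4aR,8aS)-1,1,3,6-tetramethyl-1,4,4a,7,8,8a-hexahydronaphthalen-2-yl]methyl}sulfanyl)-1H-tetrazole | CC1=C[C@H]2CC(C)=C(CSc3nnnn3-c3ccccc3)C(C)(C)[C@H]2CC1
F13 | step 27 | 1-phenyl-5-({[(4aR,8aS)-1,1,3,6-tetramethyl-1,4,4a,7,8,8a-hexahydronaphthalen-2-yl]methyl}sulfonyl)-1H-tetrazole | CC1=C[C@H]2CC(C)=C(CS(=O)(=O)c3nnnn3-c3ccccc3)C(C)(C)[C@H]2CC1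
F14 | step 23 | (2S,3R)-configured 2-methoxyprop-2-yl peroxide from 41 (epoxide intact) | CC(C)(C)[Si](c1ccccc1)(c1ccccc1)OC[C@H](C)[C@H](OOC(C)(C)OC)CC[C@@]2(C)O[C@@H]2CO[Si](c3ccccc3)(c3ccccc3)C(C)(C)C
F15 | step 23 | (2S,3R)-configured secondary hydroperoxide from F14 (epoxide intact) | CC(C)(C)[Si](c1ccccc1)(c1ccccc1)OC[C@H](C)[C@H](OO)CC[C@@]2(C)O[C@@H]2CO[Si](c3ccccc3)(c3ccccc3)C(C)(C)C
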